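**Retrosynthetic overview**

1. The target is reached from a trans-decalone ester by end-game changes only: C8 ketone to C8=CH2 (Wittig), C18 ester to CH2OAc, C15 silyl ether to CO2H.
2. Ring A is opened at C3–C4: a monocyclic ring-B bromo keto ester closes it by alkylation of the C4 ester enolate with the C3 bromide. The enabling feature is that quaternary C4 carries C18, which at the ester level makes C4 a planar α-carbon five bonds from C3 (C4–C5–C10–C1–C2–C3), while C9 lies α to the C8 carbonyl that later becomes the ring-B methylidene. C4 and C9 are therefore both correctable, and a four-isomer mixture converges on one trans-decalin.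
3. The ring-B precursor comes from a 4-substituted 3-methylcyclohexenone by three-component coupling: a C1–C3 cuprate adds at C10 anti to the C5 arm, and the enolate is alkylated at C9 by the side-chain iodide.
4. The enone comes from 2-methylcyclohexenone by CBS reduction, Johnson–Claisen rearrangement (C5 by chirality transfer, C4 as an epimer mixture) and allylic oxidation; C13 comes from (R)-3-methylglutaric acid monomethyl ester.
5. Ring order: ring B is bought as the cyclohexenone; ring A is the only ring formed, in step 10.

Key step: step 10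

Remark on the chemistry: atoms are named by labdane numbering (C4 = quaternary CH3/CH2OAc carbon, C10 = angular-methyl carbon, C8 = methylidene carbon, C9 = side-chain ring carbon, C13 = side-chain stereocentre, C15 = carboxyl carbon, C18 = acetoxymethyl carbon, C19 = C4 methyl). The target is (4R,5R,9S,10R,13S), with CH2OAc equatorial and trans to the C10 methyl.

**Route**

Step 1
Reactants: 1 2-methylcyclohex-2-en-1-one
Product: 2 (1S)-2-methylcyclohex-2-en-1-ol
Conditions: (R)-2-methyl-CBS-oxazaborolidine (0.15 equiv), BH3·SMe2, THF, −20 °C, slow addition of 1; MeOH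
Reagents that add atoms: none
Why: Corey–Bakshi–Shibata reduction; with the 2-methylvinyl arm as the large group the (R)-catalyst should deliver hydride to the face that gives the (S)-carbinol, whose configuration is later relayed to C5.

Step 2
Reactants: 2 (1S)-2-methylcyclohex-2-en-1-ol; 3 triethyl orthopropionate
Product: 5 ethyl 2-[(1S)-2-methylcyclohex-2-en-1-yl]propanoate (both C2 epimers of the propanoate), via ketene acetal 4 (not isolated)
Conditions: EtCO2H (cat.), neat, 140 °C, EtOH distilled off
Reagents that add atoms: none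
Why: Johnson–Claisen rearrangement; the suprafacial [3,3] shift of ketene acetal 4 forms the C5–C4 bond on the face that carried the C–O bond, so the carbinol configuration is transferred to C5, while C4 forms as an epimer mixture that the key step erases.

Step 3
Reactants: 5 ethyl 2-[(1S)-2-methylcyclohex-2-en-1-yl]propanoate
Product: 6 ethyl 2-[(1S)-2-methyl-4-oxocyclohex-2-en-1-yl]propanoate (both C2 epimers of the propanoate)
Conditions: Rh2(cap)4 (cap = caprolactamate, 1 mol %), t-BuOOH (70% aq), K2CO3, CH2Cl2, 23 °C
Reagents that add atoms: tert-butyl hydroperoxide, CC(C)(C)OO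
Why: Radical allylic oxidation; the unhindered ring CH2 next to the vinylic CH (C8) should be oxidised in preference to the hindered tertiary allylic C5–H, giving the 3-methylcyclohexenone pattern without touching C5.

Step 4
Reactants: 7 (3R)-5-methoxy-3-methyl-5-oxopentanoic acid [(R)-3-methylglutaric acid monomethyl ester]
Product: 8 methyl (3R)-5-hydroxy-3-methylpentanoate
Conditions: BH3·SMe2, THF, 0 → 23 °C; MeOH
Reagents that add atoms: none
Why: Chemoselective borane reduction of the carboxylic acid in the presence of the methyl ester; the stereocentre (future C13) is not involved.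

Step 5
Reactants: 8 methyl (3R)-5-hydroxy-3-methylpentanoate
Product: 9 methyl (3R)-5-{[tert-butyl(dimethyl)silyl]oxy}-3-methylpentanoate
Conditions: TBSCl, imidazole, DMF, 0 → 23 °C
Reagents that add atoms: tert-butyldimethylsilyl chloride, CC(C)(C)[Si](C)(C)Cl
Why: Imidazole-promoted silylation of the primary alcohol, run at once to forestall lactonisation of the 5-hydroxy ester; this end becomes C15.

Step 6
Reactants: 9 methyl (3R)-5-{[tert-butyl(dimethyl)silyl]oxy}-3-methylpentanoate
Product: 10 (3S)-5-{[tert-butyl(dimethyl)silyl]oxy}-3-methylpentan-1-ol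
Conditions: LiAlH4, Et2O, 0 °C; aq NaOH work-up
Reagents that add atoms: none
Why: LiAlH4 reduction of the unhindered methyl ester to the primary alcohol, which differentiates the two chain ends (the descriptor changes only through CIP priorities).

Step 7
Reactants: 10 (3S)-5-{[tert-butyl(dimethyl)silyl]oxy}-3-methylpentan-1-ol
Product: 11 tert-butyl{[(3R)-5-iodo-3-methylpentyl]oxy}dimethylsilane
Conditions: I2, PPh3, imidazole, CH2Cl2, 0 → 23 °C
Reagents that add atoms: iodine, II
Why: Appel-type iodination; iodide displaces the alkoxyphosphonium by SN2 at the primary carbon (future C11), two bonds away from the stereocentre.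

Step 8
Reactants: 6 ethyl 2-[(1S)-2-methyl-4-oxocyclohex-2-en-1-yl]propanoate; 12 2-(3-bromopropoxy)oxane; 11 tert-butyl{[(3R)-5-iodo-3-methylpentyl]oxy}dimethylsilane
Product: 16 ethyl 2-[(1S,2S)-3-[(3S)-5-{[tert-butyl(dimethyl)silyl]oxy}-3-methylpentyl]-2-methyl-2-[3-(oxan-2-yloxy)propyl]-4-oxocyclohexyl]propanoate (epimer mixture at propanoate C2 and ring C3 and the acetal carbon), via alkyllithium 13 (not isolated), via lithium dialkylcuprate 14 (not isolated), via lithium enolate 15 (not isolated)
Conditions: 12, Li, Et2O, −10 °C; CuI (copper monoiodide), Et2O/THF, −40 °C; 6, −78 → −20 °C; then 11, DMPU, −78 → 23 °C; aq NH4Cl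
Reagents that add atoms: none
Why: Three-component coupling (organocuprate 1,4-addition, then enolate alkylation); the cuprate should add to C10 anti to the adjacent C5 arm, setting quaternary C10 with its methyl cis to that arm, and the regiodefined enolate 15 is C-alkylated at C9 by the primary iodide; the C9 configuration formed here is not relied on.

Step 9
Reactants: 16 the keto ester of step 8
Product: 17 ethyl 2-[(1S,2S)-2-(3-bromopropyl)-3-[(3S)-5-{[tert-butyl(dimethyl)silyl]oxy}-3-methylpentyl]-2-methyl-4-oxocyclohexyl]propanoate (epimer mixture at propanoate C2 and ring C3)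
Conditions: CBr4, PPh3, CH2Cl2, 0 → 23 °C
Reagents that add atoms: carbon tetrabromide, BrC(Br)(Br)Br
Why: Appel-type direct conversion of a tetrahydropyranyl ether into the primary bromide via the bromophosphonium-activated acetal; the primary silyl ether, ketone and ester should be left alone under these neutral conditions.

Step 10
Reactants: 17 the bromo keto ester of step 9
Product: 20 ethyl (1R,4aS,5R,8aR)-5-[(3S)-5-{[tert-butyl(dimethyl)silyl]oxy}-3-methylpentyl]-1,4a-dimethyl-6-oxodecahydronaphthalene-1-carboxylate, via dilithium bis-enolate 18 (not isolated), via cyclized lithium enolate 19 (not isolated)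
Conditions: inverse addition of 17 to LiN(iPr)2 (2.3 equiv), THF, −78 °C; DMPU, −78 → 0 °C; then EtOH, NaOEt (cat.), 23 °C; aq NH4Cl
Reagents that add atoms: none
Why: Inverse addition to excess LiN(iPr)2 first removes the unhindered C7–H, so the C8 ketone is stored as its kinetic lithium enolate, and then the C4–H, giving bis-enolate 18 in which only the more basic ester enolate carbon can reach C3; intramolecular SN2 displacement of bromide (6-exo-tet) closes ring A and makes C4 quaternary. The closest known reaction type is the intramolecular ester enolate alkylation under allylic-strain control, combined with the use of a kinetic enolate as an in-flask protecting group for a ketone. C5 and C10 are already set with the C4 arm and the C1–C3 arm trans on ring B, so only the trans-fused chair closure is available. The C4 enolate is planar, so both C4 epimers of 17 give the same intermediate, and A(1,3) strain between the enolate oxygens and the C6/C10 substituents of C5 should keep C5–H in the enolate plane, so that C3 bonds to the face next to C10, leaving the C19 methyl axial (syn to the C10 methyl) and the ester equatorial. Ethanol then reprotonates C7, and the ethoxide present (matched to the ethyl ester, so that ester exchange changes nothing) equilibrates C9 through the C8 enolate to the equatorial side chain of the trans-decalone, so the four diastereomers of 17 should converge on one. The selectivity needed is alkylation by the ester enolate and not by the ketone enolate, which rests on kinetic C7 deprotonation (the C9 enolate that could close a five-membered ring should not form at −78 °C) and on ring size (O- or C7-alkylation would need seven-membered rings).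

Step 11
Reactants: 20 the keto ester of step 10
Product: 21 ethyl (1R,4aR,5S,8aR)-5-[(3S)-5-{[tert-butyl(dimethyl)silyl]oxy}-3-methylpentyl]-1,4a-dimethyl-6-methylidenedecahydronaphthalene-1-carboxylate
Conditions: Ph3PCH3Br, KOtBu, toluene, 90 °C
Reagents that add atoms: methyltriphenylphosphonium bromide, C[P+](c1ccccc1)(c1ccccc1)c1ccccc1.[Br-]
Why: Wittig methylenation of the hindered C8 ketone; under the basic conditions C9 stays at its thermodynamic equatorial configuration and the neopentyl-type ester is inert.

Step 12
Reactants: 21 the methylidene ester of step 11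
Product: 22 [(1R,4aR,5S,8aR)-5-[(3S)-5-{[tert-butyl(dimethyl)silyl]oxy}-3-methylpentyl]-1,4a-dimethyl-6-methylidenedecahydronaphthalen-1-yl]methanol
Conditions: LiAlH4, THF, 0 → 23 °C; aq NaOH work-up
Reagents that add atoms: none
Why: LiAlH4 reduction of the hindered equatorial ester to the primary alcohol (C18); the alkene and the silyl ether are inert.

Step 13
Reactants: 22 the alcohol of step 12
Product: 23 [(1R,4aR,5S,8aR)-5-[(3S)-5-{[tert-butyl(dimethyl)silyl]oxy}-3-methylpentyl]-1,4a-dimethyl-6-methylidenedecahydronaphthalen-1-yl]methyl acetate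
Conditions: Ac2O, pyridine, DMAP (cat.), CH2Cl2, 23 °C
Reagents that add atoms: acetic anhydride, CC(=O)OC(C)=O
Why: DMAP-catalysed acetylation of the neopentyl primary alcohol.

Step 14
Reactants: 23 the acetate of step 13
Product: 24 (3S)-5-[(1S,4aR,5R,8aR)-5-[(acetyloxy)methyl]-5,8a-dimethyl-2-methylidenedecahydronaphthalen-1-yl]-3-methylpentanoic acid (target)
Conditions: CrO3, H2SO4, H2O, acetone, 0 °C
Reagents that add atoms: water, O
Why: Jones oxidation applied directly to the primary silyl ether; acid cleaves the Si–O bond and chromic acid oxidises the freed alcohol through the aldehyde hydrate to the acid, while the acetate and the 1,1-disubstituted alkene should tolerate the short exposure at 0 °C.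

**Compound list**

1 | 2-methylcyclohex-2-en-1-one | CC1=CCCCC1=O | starting material
2 | (1S)-2-methylcyclohex-2-en-1-ol | CC1=CCCC[C@@H]1O | intermediate
3 | triethyl orthopropionate (1,1,1-triethoxypropane) | CCC(OCC)(OCC)OCC | starting material
4 | 1-ethoxy-1-{[(1S)-2-methylcyclohex-2-en-1-yl]oxy}prop-1-ene (ketene acetal, E/Z mixture) | CC=C(OCC)O[C@H]1CCCC=C1C | intermediate
5 | ethyl 2-[(1S)-2-methylcyclohex-2-en-1-yl]propanoate (both C2 epimers of the propanoate) | CCOC(=O)C(C)[C@@H]1CCCC=C1C | intermediate
6 | ethyl 2-[(1S)-2-methyl-4-oxocyclohex-2-en-1-yl]propanoate (both C2 epimers of the propanoate) | CCOC(=O)C(C)[C@@H]1CCC(=O)C=C1C | intermediate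
7 | (3R)-5-methoxy-3-methyl-5-oxopentanoic acid [(R)-3-methylglutaric acid monomethyl ester] | COC(=O)C[C@H](C)CC(=O)O | starting material
8 | methyl (3R)-5-hydroxy-3-methylpentanoate | COC(=O)C[C@H](C)CCO | intermediate
9 | methyl (3R)-5-{[tert-butyl(dimethyl)silyl]oxy}-3-methylpentanoate | COC(=O)C[C@H](C)CCO[Si](C)(C)C(C)(C)C | intermediate
10 | (3S)-5-{[tert-butyl(dimethyl)silyl]oxy}-3-methylpentan-1-ol | OCC[C@H](C)CCO[Si](C)(C)C(C)(C)C | intermediate
11 | tert-butyl{[(3R)-5-iodo-3-methylpentyl]oxy}dimethylsilane | ICC[C@H](C)CCO[Si](C)(C)C(C)(C)C | intermediate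
12 | 2-(3-bromopropoxy)oxane (racemic) | BrCCCOC1CCCCO1 | starting material
13 | [3-(oxan-2-yloxy)propyl]lithium | [Li]CCCOC1CCCCO1 | intermediate
14 | lithium bis[3-(oxan-2-yloxy)propyl]cuprate | [Li+].C(CCOC1CCCCO1)[Cu-]CCCOC1CCCCO1 | intermediate
15 | C8 lithium enolate (C8=C9) from 1,4-addition to 6, new C10–C1 bond trans to the C5 arm | CCOC(=O)C(C)[C@@H]1CCC(O[Li])=C[C@@]1(C)CCCOC2CCCCO2 | intermediate
16 | ethyl 2-[(1S,2S)-3-[(3S)-5-{[tert-butyl(dimethyl)silyl]oxy}-3-methylpentyl]-2-methyl-2-[3-(oxan-2-yloxy)propyl]-4-oxocyclohexyl]propanoate (epimer mixture at propanoate C2, ring C3 and the acetal carbon) | CCOC(=O)C(C)[C@@H]1CCC(=O)C(CC[C@H](C)CCO[Si](C)(C)C(C)(C)C)[C@@]1(C)CCCOC2CCCCO2 | intermediate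
17 | ethyl 2-[(1S,2S)-2-(3-bromopropyl)-3-[(3S)-5-{[tert-butyl(dimethyl)silyl]oxy}-3-methylpentyl]-2-methyl-4-oxocyclohexyl]propanoate (epimer mixture at propanoate C2 and ring C3) | CCOC(=O)C(C)[C@@H]1CCC(=O)C(CC[C@H](C)CCO[Si](C)(C)C(C)(C)C)[C@@]1(C)CCCBr | intermediate
18 | dilithium bis-enolate of 17 (C7=C8–OLi ketone enolate and C4=C18 ester enolate) | CCOC(O[Li])=C(C)[C@@H]1CC=C(O[Li])C(CC[C@H](C)CCO[Si](C)(C)C(C)(C)C)[C@@]1(C)CCCBr | intermediate
19 | C7 lithium enolate of the cyclized trans-decalone ester (C9 epimer mixture) | [Li]OC1=CC[C@H]2[C@](C)(C(=O)OCC)CCC[C@]2(C)C1CC[C@H](C)CCO[Si](C)(C)C(C)(C)C | intermediate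
20 | ethyl (1R,4aS,5R,8aR)-5-[(3S)-5-{[tert-butyl(dimethyl)silyl]oxy}-3-methylpentyl]-1,4a-dimethyl-6-oxodecahydronaphthalene-1-carboxylate | O=C1CC[C@H]2[C@](C)(C(=O)OCC)CCC[C@]2(C)[C@H]1CC[C@H](C)CCO[Si](C)(C)C(C)(C)C | intermediate
21 | ethyl (1R,4aR,5S,8aR)-5-[(3S)-5-{[tert-butyl(dimethyl)silyl]oxy}-3-methylpentyl]-1,4a-dimethyl-6-methylidenedecahydronaphthalene-1-carboxylate | C=C1CC[C@H]2[C@](C)(C(=O)OCC)CCC[C@]2(C)[C@H]1CC[C@H](C)CCO[Si](C)(C)C(C)(C)C | intermediate
22 | [(1R,4aR,5S,8aR)-5-[(3S)-5-{[tert-butyl(dimethyl)silyl]oxy}-3-methylpentyl]-1,4a-dimethyl-6-methylidenedecahydronaphthalen-1-yl]methanol | C=C1CC[C@H]2[C@](C)(CO)CCC[C@]2(C)[C@H]1CC[C@H](C)CCO[Si](C)(C)C(C)(C)C | intermediate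
23 | [(1R,4aR,5S,8aR)-5-[(3S)-5-{[tert-butyl(dimethyl)silyl]oxy}-3-methylpentyl]-1,4a-dimethyl-6-methylidenedecahydronaphthalen-1-yl]methyl acetate | C=C1CC[C@H]2[C@](C)(COC(C)=O)CCC[C@]2(C)[C@H]1CC[C@H](C)CCO[Si](C)(C)C(C)(C)C | intermediate
24 | (3S)-5-[(1S,4aR,5R,8aR)-5-[(acetyloxy)methyl]-5,8a-dimethyl-2-methylidenedecahydronaphthalen-1-yl]-3-methylpentanoic acid | C=C1CC[C@H]2[C@](C)(COC(C)=O)CCC[C@]2(C)[C@H]1CC[C@H](C)CC(=O)O | target

**Step count and risks**

Total step count: 14. Longest linear sequence: 11 steps (steps 4–7 and then 8–14, from (R)-3-methylglutaric acid monomethyl ester 7 to target 24); the ring-B branch (steps 1–3) joins this sequence at step 8.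

Steps most likely to fail:

1. Step 10. Proton transfer between the enolate sites could move the ketone enolate from C7 to C9, which would then close a five-membered ring onto C3, or the ketone enolate could be alkylated in place of the ester enolate. The fallback takes the ketone out of the ring closure. It sets out from 17: ketalisation with 1,2-bis(trimethylsilyloxy)ethane and catalytic TMSOTf in CH2Cl2 at −78 °C should give the ethylene ketal of 17 F1. LiN(iPr)2 (1.2 equiv) with DMPU then closes ring A on a substrate whose only acidic C–H is C4–H, under the same allylic-strain control, to give the ethylene ketal of the bicyclic ester F2. Transketalisation with catalytic I2 in acetone, followed by NaOEt in EtOH to equilibrate C9, comes back to the route at 20.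

2. Step 8. C-alkylation at the hindered C9 enolate carbon (next to quaternary C10) may be slow enough for enolate proton exchange, O-alkylation and elimination of the iodide to take over. The fallback replaces the alkylation by aldol condensation and hydrogenation. It sets out from 6 and 10: oxidation of 10 with Dess–Martin periodinane gives (3R)-5-{[tert-butyl(dimethyl)silyl]oxy}-3-methylpentanal F3. Enolate 15, generated from 6 as in step 8, is trapped with F3 at −78 °C to give the aldol adduct F4. Mesylation (MsCl, Et3N) and elimination with DBU give the 2-alkylidene ketone F5, and hydrogenation of the conjugated C=C (H2, Pd/C, EtOAc) comes back to the route at 16.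

3. Step 9. The primary silyl ether may be cleaved along with the acetal, leading on to a dibromide. The fallback separates deprotection from activation. It sets out from 16: PPTS in EtOH at 45 °C should remove only the tetrahydropyranyl group to give the primary alcohol ethyl 2-[(1S,2S)-3-[(3S)-5-{[tert-butyl(dimethyl)silyl]oxy}-3-methylpentyl]-2-(3-hydroxypropyl)-2-methyl-4-oxocyclohexyl]propanoate F6. Brief Appel bromination of the free alcohol (CBr4, PPh3, CH2Cl2, 0 °C) comes back to the route at 17.

Further compounds
F1 | step 10 | ethylene ketal (1,4-dioxaspiro[4.5]decane) of bromo keto ester 17 (epimer mixture at propanoate C2 and at C9) | CCOC(=O)C(C)[C@@H]1CCC2(OCCO2)C(CC[C@H](C)CCO[Si](C)(C)C(C)(C)C)[C@@]1(C)CCCBr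
F2 | step 10 | ethylene ketal of the cyclized trans-decalin ester (C4 set, C9 epimer mixture) | C12(OCCO1)CC[C@H]3[C@](C)(C(=O)OCC)CCC[C@]3(C)C2CC[C@H](C)CCO[Si](C)(C)C(C)(C)C
F3 | step 8 | (3R)-5-{[tert-butyl(dimethyl)silyl]oxy}-3-methylpentanal | O=CC[C@H](C)CCO[Si](C)(C)C(C)(C)C
F4 | step 8 | aldol adduct of enolate 15 and F3 (ring C9 bears the 1-hydroxy-3-methylpentyl chain, diastereomer mixture) | CCOC(=O)C(C)[C@@H]1CCC(=O)C(C(O)C[C@H](C)CCO[Si](C)(C)C(C)(C)C)[C@@]1(C)CCCOC2CCCCO2
F5 | step 8 | 2-alkylidene ketone from dehydration of F4 (C9=C11 double bond) | CCOC(=O)C(C)[C@@H]1CCC(=O)C(=CC[C@H](C)CCO[Si](C)(C)C(C)(C)C)[C@@]1(C)CCCOC2CCCCO2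
F6 | step 9 | ethyl 2-[(1S,2S)-3-[(3S)-5-{[tert-butyl(dimethyl)silyl]oxy}-3-methylpentyl]-2-(3-hydroxypropyl)-2-methyl-4-oxocyclohexyl]propanoate (epimer mixture at propanoate C2 and ring C3) | CCOC(=O)C(C)[C@@H]1CCC(=O)C(CC[C@H](C)CCO[Si](C)(C)C(C)(C)C)[C@@]1(C)CCCO
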